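**Plan**
Enabling feature: in ring C the ether bond O1–C8a ties the oxygen of the secondary benzylic carbinol C2 to an sp2 carbon of ring A, so the ring can be closed at the arene without touching any bond at C2.
Cuts, in retrosynthetic order: 5-O–CH3; C4=O back to a silylated C4 carbinol; O1–C8a (aryl triflate plus C2–OH); C2 carbinol back to the ketone; C3–C4 (aldol); then the triflate, C4a–CHO and C6–prenyl on ring A.
Forward: ring A (from 3,5-dimethoxyphenol) is prenylated between its methoxy groups, formylated ortho to OH and triflated; a ring B acetophenone enolate joins C3 to C4; ring C closes last.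
Stereochemistry: C2 (S) is set by transfer hydrogenation of the ring B aryl ketone with RuCl[(S,S)-TsDPEN](p-cymene) and is retained to the end; C4 is carried as both epimers and erased by oxidation.
Ring A regiochemistry: one formylation desymmetrises the mirror-symmetric phenol, and the C4 carbonyl finally singles out the 5-OMe for cleavage.

Key step: step 9

Remark: flavanone numbering (O1, C2, C3, C4, C4a, C5–C8, C8a; ring B primed) is also used for the open-chain precursors. The C4 carbinol centre is formed racemic in step 7 and carried as both epimers, so it has no descriptor in the SMILES of 12–16.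

Step 1
Reactants: 1 3,5-dimethoxyphenol
Product: 2 (3,5-dimethoxyphenoxy)triisopropylsilane
Conditions: TIPSCl, imidazole, DMF, rt
Reagents that add atoms: triisopropylsilyl chloride, CC(C)[Si](Cl)(C(C)C)C(C)C
Why: Imidazole-promoted O-silylation of a phenol; the bulky TIPS group resists attack of n-BuLi at silicon and, as a poor and hindered directing group, shields the two carbons next to it in step 2.

Step 2
Reactants: 2 (3,5-dimethoxyphenoxy)triisopropylsilane; 3 prenyl bromide (1-bromo-3-methylbut-2-ene)
Product: 5 [3,5-dimethoxy-4-(3-methylbut-2-enyl)phenoxy]triisopropylsilane, via aryllithium 4 (not isolated)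
Conditions: n-BuLi, THF, 0 °C to rt; then CuBr·SMe2 (10 mol %), 3, −78 °C to rt
Reagents that add atoms: none
Why: Directed ortho-metalation takes place at the carbon flanked by both methoxy groups (cooperative 1,3-directing pair) in preference to the positions beside OTIPS, and copper-assisted SN2 alkylation of such 2,6-dimethoxyaryllithiums at the primary carbon of prenyl bromide is standard prenylarene chemistry.

Step 3
Reactants: 5 [3,5-dimethoxy-4-(3-methylbut-2-enyl)phenoxy]triisopropylsilane
Product: 6 3,5-dimethoxy-4-(3-methylbut-2-enyl)phenol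
Conditions: Bu4NF, AcOH, THF, 0 °C
Reagents that add atoms: none
Why: Fluoride cleavage of an aryl silyl ether is fast and leaves the methyl ethers and the trisubstituted alkene untouched.

Step 4
Reactants: 6 3,5-dimethoxy-4-(3-methylbut-2-enyl)phenol
Product: 7 6-hydroxy-2,4-dimethoxy-3-(3-methylbut-2-enyl)benzaldehyde
Conditions: MgCl2, Et3N, (CH2O)n, MeCN, reflux; then cold 1 M HCl
Reagents that add atoms: paraformaldehyde (as formaldehyde), C=O
Why: In the Casnati–Skattebøl ortho-formylation magnesium holds phenoxide and formaldehyde together so that carbon is attached only ortho to oxygen, the two ortho positions of the mirror-symmetric phenol are equivalent so that one aldehyde should result, and the non-acidic medium spares the prenyl group.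

Step 5
Reactants: 7 6-hydroxy-2,4-dimethoxy-3-(3-methylbut-2-enyl)benzaldehyde
Product: 8 2-formyl-3,5-dimethoxy-4-(3-methylbut-2-enyl)phenyl trifluoromethanesulfonate
Conditions: Tf2O, pyridine, CH2Cl2, 0 °C
Reagents that add atoms: triflic anhydride, O=S(=O)(OS(=O)(=O)C(F)(F)F)C(F)(F)F
Why: O-Triflation of a salicylaldehyde with Tf2O is routine, and pyridine buffers the acid that could otherwise protonate the prenyl alkene.

Step 6
Reactants: 9 4'-hydroxyacetophenone
Product: 10 4'-(triisopropylsilyloxy)acetophenone
Conditions: TIPSCl, imidazole, DMF, rt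
Reagents that add atoms: triisopropylsilyl chloride, CC(C)[Si](Cl)(C(C)C)C(C)C
Why: Standard phenol silylation; TIPS is chosen over TBS because the aryl silyl ether must later survive an amide base, formic acid/Et3N and hot Cs2CO3.

Step 7
Reactants: 10 4'-(triisopropylsilyloxy)acetophenone; 8 2-formyl-3,5-dimethoxy-4-(3-methylbut-2-enyl)phenyl trifluoromethanesulfonate
Product: 13 rac-3-(tert-butyldimethylsilyloxy)-3-[2,4-dimethoxy-3-(3-methylbut-2-enyl)-6-(trifluoromethylsulfonyloxy)phenyl]-1-[4-(triisopropylsilyloxy)phenyl]propan-1-one, via lithium enolate 11 (not isolated), via lithium aldolate 12 (not isolated)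
Conditions: LiN(SiMe3)2, THF, −78 °C; then 8, −78 °C; then TBSOTf, 2,6-lutidine, −78 to −40 °C
Reagents that add atoms: tert-butyldimethylsilyl triflate, CC(C)(C)[Si](C)(C)OS(=O)(=O)C(F)(F)F
Why: Crossed lithium aldol addition of a methyl ketone enolate to a non-enolisable aldehyde forms C3–C4, and O-silylation of the aldolate in the same flask locks the adduct before retro-aldol, dehydration to the chalcone or triflyl transfer from the neighbouring sulfonate can set in; the new C4 centre is deliberately formed racemic because step 11 erases it.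

Step 8
Reactants: 13 rac-3-(tert-butyldimethylsilyloxy)-3-[2,4-dimethoxy-3-(3-methylbut-2-enyl)-6-(trifluoromethylsulfonyloxy)phenyl]-1-[4-(triisopropylsilyloxy)phenyl]propan-1-one
Product: 14 (1S,3RS)-3-(tert-butyldimethylsilyloxy)-3-[2,4-dimethoxy-3-(3-methylbut-2-enyl)-6-(trifluoromethylsulfonyloxy)phenyl]-1-[4-(triisopropylsilyloxy)phenyl]propan-1-ol
Conditions: RuCl[(S,S)-TsDPEN](p-cymene) (2 mol %), HCO2H/Et3N (5:2), EtOAc, 30 °C
Reagents that add atoms: none
Why: In the Noyori–Ikariya asymmetric transfer hydrogenation the ruthenium hydride from the (S,S)-catalyst places the conjugated ring B aryl group under its p-cymene ligand and delivers hydride to the Re face of the ketone, which sets C2 as S under catalyst control for both enantiomers of 13, while formic acid makes the reduction of this electron-rich ketone irreversible and leaves triflate, alkene and silyl ethers alone.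

Step 9
Reactants: 14 (1S,3RS)-3-(tert-butyldimethylsilyloxy)-3-[2,4-dimethoxy-3-(3-methylbut-2-enyl)-6-(trifluoromethylsulfonyloxy)phenyl]-1-[4-(triisopropylsilyloxy)phenyl]propan-1-ol
Product: 15 (2S,4RS)-4-(tert-butyldimethylsilyloxy)-5,7-dimethoxy-6-(3-methylbut-2-enyl)-4'-(triisopropylsilyloxy)flavan
Conditions: Pd(OAc)2 (5 mol %), 2-(di-tert-butylphosphino)-1,1'-binaphthyl (6 mol %), Cs2CO3 (1.5 equiv), toluene, 70 °C
Reagents that add atoms: none
Why: Pd(OAc)2 is reduced in situ to a monoligated zerovalent palladium complex that inserts into the C8a–OTf bond; the C2 hydroxyl binds to the cationic divalent arylpalladium centre, Cs2CO3 removes its proton, and the seven-membered aryl(alkoxo)palladacycle (Pd, C8a, C4a, C4, C3, C2, O1) undergoes C–O reductive elimination. The closest known reaction type is the Buchwald-type intramolecular etherification of aryl halides and sulfonates with tethered secondary alcohols, which turns enantioenriched carbinols into chromans without loss of configuration. Ring C closes as a six-membered ring by contraction of that palladacycle, O1 bonding to the sp2 carbon C8a, so the closure is metal-templated and is not a displacement at C2. No stereocentre is created: only the O–H bond of the carbinol is broken, so C2 stays S, and both C4 epimers should cyclise to products that converge in step 11. The selectivity needed is reductive elimination ahead of β-hydride elimination from C2–H and ahead of S–O cleavage of the triflate; the bulky di-tert-butylbiaryl ligand, the ortho C4a branch that compresses the aryl–Pd–O angle and the meta placement of both methoxy groups relative to C8a favour the former, and sparingly soluble Cs2CO3 in dry toluene spares the sulfonate. The TBS group keeps the C4 oxygen off palladium (a free C4–OH would form a five-membered chelate and deliver hydride), the lack of a carbonyl excludes retro-aldol and retro-oxa-Michael loss of C2, the TIPS ether withstands carbonate, and the prenyl alkene sits para to C8a, out of reach of a Heck reaction.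

Step 10
Reactants: 15 (2S,4RS)-4-(tert-butyldimethylsilyloxy)-5,7-dimethoxy-6-(3-methylbut-2-enyl)-4'-(triisopropylsilyloxy)flavan
Product: 16 (2S,4RS)-4'-hydroxy-5,7-dimethoxy-6-(3-methylbut-2-enyl)flavan-4-ol
Conditions: Bu4NF/AcOH (1:1, excess), THF, 0 °C to rt; neutral work-up, used without chromatography
Reagents that add atoms: none
Why: Fluoride-driven desilylation of both ethers is run before any carbonyl exists and is buffered with AcOH, so that neither a ring B phenoxide (quinone-methide opening of the C2–O1 bond) nor acid (ionisation at the electron-rich benzylic C4) can build up and C2 stays S.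

Step 11
Reactants: 16 (2S,4RS)-4'-hydroxy-5,7-dimethoxy-6-(3-methylbut-2-enyl)flavan-4-ol
Product: 17 (2S)-4'-hydroxy-5,7-dimethoxy-6-(3-methylbut-2-enyl)flavanone
Conditions: MnO2 (activated, excess), CH2Cl2, rt
Reagents that add atoms: none
Why: Neutral heterogeneous MnO2 oxidation of a strongly activated benzylic alcohol lets both C4 epimers converge on one ketone, normally tolerates a simple monohydric phenol and a trisubstituted alkene, and by the absence of base avoids retro-oxa-Michael opening at C2.

Step 12
Reactants: 17 (2S)-4'-hydroxy-5,7-dimethoxy-6-(3-methylbut-2-enyl)flavanone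
Product: 18 (2S)-5,4'-dihydroxy-7-methoxy-6-(3-methylbut-2-enyl)flavanone
Conditions: MgI2·OEt2 (excess), THF, 50 °C; then H2O
Reagents that add atoms: none
Why: In this chelation-directed aryl methyl ether cleavage the magnesium ion held between the C4 carbonyl and the peri 5-OMe oxygen activates only that methyl group for SN2 attack by iodide, the 7-OMe lacks such a neighbour, and the reagent is established for 5-O-methyl prenylflavanones with free phenols, its near-neutral medium sparing the prenyl group and C2.

**Compound list**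
1 | 3,5-dimethoxyphenol | COc1cc(O)cc(OC)c1 | starting material
2 | (3,5-dimethoxyphenoxy)triisopropylsilane | COc1cc(O[Si](C(C)C)(C(C)C)C(C)C)cc(OC)c1 | intermediate
3 | prenyl bromide | CC(C)=CCBr | starting material
4 | 2,6-dimethoxy-4-(triisopropylsilyloxy)phenyllithium | COc1cc(O[Si](C(C)C)(C(C)C)C(C)C)cc(OC)c1[Li] | intermediate
5 | [3,5-dimethoxy-4-(3-methylbut-2-enyl)phenoxy]triisopropylsilane | COc1cc(O[Si](C(C)C)(C(C)C)C(C)C)cc(OC)c1CC=C(C)C | intermediate
6 | 3,5-dimethoxy-4-(3-methylbut-2-enyl)phenol | COc1cc(O)cc(OC)c1CC=C(C)C | intermediate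
7 | 6-hydroxy-2,4-dimethoxy-3-(3-methylbut-2-enyl)benzaldehyde | COc1cc(O)c(C=O)c(OC)c1CC=C(C)C | intermediate
8 | 2-formyl-3,5-dimethoxy-4-(3-methylbut-2-enyl)phenyl trifluoromethanesulfonate | COc1cc(OS(=O)(=O)C(F)(F)F)c(C=O)c(OC)c1CC=C(C)C | intermediate
9 | 4'-hydroxyacetophenone | CC(=O)c1ccc(O)cc1 | starting material
10 | 4'-(triisopropylsilyloxy)acetophenone | CC(=O)c1ccc(O[Si](C(C)C)(C(C)C)C(C)C)cc1 | intermediate
11 | lithium enolate of 10 | [Li+].[O-]C(=C)c1ccc(O[Si](C(C)C)(C(C)C)C(C)C)cc1 | intermediate
12 | racemic lithium aldolate from 11 and 8 | [Li+].[O-]C(CC(=O)c1ccc(O[Si](C(C)C)(C(C)C)C(C)C)cc1)c1c(OC)c(CC=C(C)C)c(OC)cc1OS(=O)(=O)C(F)(F)F | intermediate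
13 | rac-3-(tert-butyldimethylsilyloxy)-3-[2,4-dimethoxy-3-prenyl-6-(trifluoromethylsulfonyloxy)phenyl]-1-[4-(triisopropylsilyloxy)phenyl]propan-1-one | COc1cc(OS(=O)(=O)C(F)(F)F)c(c(OC)c1CC=C(C)C)C(O[Si](C)(C)C(C)(C)C)CC(=O)c1ccc(O[Si](C(C)C)(C(C)C)C(C)C)cc1 | intermediate
14 | (1S,3RS)-3-(tert-butyldimethylsilyloxy)-3-[2,4-dimethoxy-3-prenyl-6-(trifluoromethylsulfonyloxy)phenyl]-1-[4-(triisopropylsilyloxy)phenyl]propan-1-ol | COc1cc(OS(=O)(=O)C(F)(F)F)c(c(OC)c1CC=C(C)C)C(O[Si](C)(C)C(C)(C)C)C[C@H](O)c1ccc(O[Si](C(C)C)(C(C)C)C(C)C)cc1 | intermediate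
15 | (2S,4RS)-4-(tert-butyldimethylsilyloxy)-5,7-dimethoxy-6-prenyl-4'-(triisopropylsilyloxy)flavan | COc1cc2c(c(OC)c1CC=C(C)C)C(O[Si](C)(C)C(C)(C)C)C[C@@H](c1ccc(O[Si](C(C)C)(C(C)C)C(C)C)cc1)O2 | intermediate
16 | (2S,4RS)-4'-hydroxy-5,7-dimethoxy-6-prenylflavan-4-ol | COc1cc2c(c(OC)c1CC=C(C)C)C(O)C[C@@H](c1ccc(O)cc1)O2 | intermediate
17 | (2S)-4'-hydroxy-5,7-dimethoxy-6-prenylflavanone | COc1cc2c(c(OC)c1CC=C(C)C)C(=O)C[C@@H](c1ccc(O)cc1)O2 | intermediate
18 | (2S)-5,4'-dihydroxy-7-methoxy-6-(3-methylbut-2-enyl)flavanone | COc1cc2c(c(O)c1CC=C(C)C)C(=O)C[C@@H](c1ccc(O)cc1)O2 | target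

**Step count**
Total step count: 12. Longest linear sequence: 11 steps (steps 1–5 and 7–12, from 3,5-dimethoxyphenol 1). Step 6 lies on the ring B branch.

**Steps most likely to fail**

First, step 9. Three processes may outrun C–O reductive elimination:
- β-hydride elimination from the palladium alkoxide, which reduces the arene and oxidises the carbinol
- S–O cleavage of the triflate by carbonate
- a base-induced shift of the TBS group from the C4 oxygen to the C2 oxygen

The fallback closes ring C at the other end of O1, by SN2 displacement at C2 with inversion, and sets out from ketone 13. Transfer hydrogenation with RuCl[(R,R)-TsDPEN](p-cymene) in HCO2H/Et3N should give the (1R,3RS)-carbinol triflate F1. Miyaura borylation (PdCl2(dppf), B2pin2, KOAc, dioxane, 80 °C) exchanges the sulfonate for boron and gives the pinacol arylboronate F2. NaBO3·4H2O in THF/H2O oxidises it to the free C8a phenol F3 while the TIPS aryl ether stays in place. Intramolecular Mitsunobu etherification (PPh3, DIAD, toluene, 0 °C; 6-exo-tet) then turns C2 from R into S and comes back to the route at flavan 15.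

Second, step 7. Four processes may erode the adduct:
- reversal of the addition with this hindered, electron-rich aldehyde
- E1cB loss of the C4 oxygen
- transfer of the triflyl group from the C8a oxygen to the adjacent lithium alkoxide
- sluggish silylation of the crowded aldolate

The fallback forms C3–C4 under Lewis acid instead of base, so that no free alkoxide ever sits next to the sulfonate, and sets out from ketone 10. TMSOTf and Et3N in CH2Cl2 at 0 °C give the trimethylsilyl enol ether F4. Its Mukaiyama aldol addition to aldehyde 8 (BF3·OEt2, CH2Cl2, −78 °C) gives, after aqueous work-up, the racemic β-hydroxy ketone F5. TBSOTf and 2,6-lutidine in CH2Cl2 at −78 °C silylate the carbinol, and the route is rejoined at 13.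

Third, step 12. Lewis-acid-assisted opening of ring C to the chalcone and reclosure would erode the configuration at C2, and electron push from the free 4'-hydroxyl would help it. Prolonged heating may also let the liberated 5-OH add to the prenyl alkene. The fallback changes the order of unmasking: the ring B phenol is capped while the Lewis acid acts and is released last under weakly acidic fluoride. It sets out from flavanone 17. TBSCl and imidazole in CH2Cl2 at 0 °C give the 4'-O-TBS 5,7-dimethoxyflavanone F6. MgI2·OEt2 in THF cleaves the chelated methyl ether to give the 4'-O-TBS 5-hydroxyflavanone F7. Et3N·3HF in THF at rt removes the silyl group without base and arrives at target 18.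

Further compounds
F1 | step 9 | (1R,3RS)-3-(tert-butyldimethylsilyloxy)-3-[2,4-dimethoxy-3-prenyl-6-(trifluoromethylsulfonyloxy)phenyl]-1-[4-(triisopropylsilyloxy)phenyl]propan-1-ol | COc1cc(OS(=O)(=O)C(F)(F)F)c(c(OC)c1CC=C(C)C)C(O[Si](C)(C)C(C)(C)C)C[C@@H](O)c1ccc(O[Si](C(C)C)(C(C)C)C(C)C)cc1
F2 | step 9 | (1R,3RS)-3-(tert-butyldimethylsilyloxy)-3-[2,4-dimethoxy-3-prenyl-6-(4,4,5,5-tetramethyl-1,3,2-dioxaborolan-2-yl)phenyl]-1-[4-(triisopropylsilyloxy)phenyl]propan-1-ol | COc1cc(B2OC(C)(C)C(C)(C)O2)c(c(OC)c1CC=C(C)C)C(O[Si](C)(C)C(C)(C)C)C[C@@H](O)c1ccc(O[Si](C(C)C)(C(C)C)C(C)C)cc1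
F3 | step 9 | (1R,3RS)-3-(tert-butyldimethylsilyloxy)-3-[6-hydroxy-2,4-dimethoxy-3-prenylphenyl]-1-[4-(triisopropylsilyloxy)phenyl]propan-1-ol | COc1cc(O)c(c(OC)c1CC=C(C)C)C(O[Si](C)(C)C(C)(C)C)C[C@@H](O)c1ccc(O[Si](C(C)C)(C(C)C)C(C)C)cc1
F4 | step 7 | triisopropyl{4-[1-(trimethylsilyloxy)vinyl]phenoxy}silane | C=C(O[Si](C)(C)C)c1ccc(O[Si](C(C)C)(C(C)C)C(C)C)cc1
F5 | step 7 | rac-3-hydroxy-3-[2,4-dimethoxy-3-prenyl-6-(trifluoromethylsulfonyloxy)phenyl]-1-[4-(triisopropylsilyloxy)phenyl]propan-1-one | COc1cc(OS(=O)(=O)C(F)(F)F)c(c(OC)c1CC=C(C)C)C(O)CC(=O)c1ccc(O[Si](C(C)C)(C(C)C)C(C)C)cc1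
F6 | step 12 | (2S)-4'-(tert-butyldimethylsilyloxy)-5,7-dimethoxy-6-prenylflavanone | COc1cc2c(c(OC)c1CC=C(C)C)C(=O)C[C@@H](c1ccc(O[Si](C)(C)C(C)(C)C)cc1)O2
F7 | step 12 | (2S)-4'-(tert-butyldimethylsilyloxy)-5-hydroxy-7-methoxy-6-prenylflavanone | COc1cc2c(c(O)c1CC=C(C)C)C(=O)C[C@@H](c1ccc(O[Si](C)(C)C(C)(C)C)cc1)O2
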